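Its constants were set for the occasion; the rest is arithmetic.

I decide to follow one ratio through this flask, c(starting complex) over c(enzyme), and to read the shares of the catalyst from it.

starting material 0.020 M; solid second substrate 5.00 equiv; enzyme 0.0035 mol%; added ligand 2.6 µM

    starting material + enzyme ⇌ starting complex (K1 = 1100 M⁻¹, k1 = 14000 M⁻¹ s⁻¹)
    second substrate + starting complex ⇌ ternary complex (K2 = 16 M⁻¹, k2 = 21000 M⁻¹ s⁻¹)
    ternary complex → enzyme + product (k3 = 930 min⁻¹)
    enzyme + added ligand ⇌ idle complex (K4 = 3.5 × 10⁵ M⁻¹, k4 = 2.2 × 10⁵ M⁻¹ min⁻¹)
    solid second substrate ⇌ second substrate, rate k5*(cs5 - [second substrate]) while solid is left; crystals form when [second substrate] > cs5 (cs5 = 12 mM, k5 = 0.032 min⁻¹)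

1. the form that holds most of the catalyst when 10% of the starting material are converted (idle complex / enzyme / ternary complex / starting complex)
2. its share of the catalyst then

The catalyst charged is 0.700 µM, and the added ligand exceeds it, so I keep c(added ligand) at its charge, which gives 0.910 idle complex per enzyme. With binding balanced and 10% converted, starting complex per enzyme is 19.8. That puts 91.2% of the catalyst on starting complex before ternary complex is counted.

Next comes c(second substrate). Ternary complex falls back 84.7 times faster than it goes on, so I hold it balanced with starting complex, and second substrate is consumed pseudo-first-order with coefficient 0.00950 min⁻¹. Set against dissolution, and with that coefficient held, this gives a plateau of 9.25 mM in my reckoning, approached with a time of 24.1 min. Integrating to 2.00 mM of product takes about 43.4 min, when c(second substrate) is 7.73 mM. Ternary complex per starting complex is then 0.124, and I commit to 82.0% on starting complex, the resting state of the round.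

The weak link is the balanced first binding. Starting complex also leaves forward, at 115 min⁻¹, beside falling back at 764 min⁻¹. So I name the load, 17.2: the steady-state c(starting complex) over c(enzyme), which is the balanced ratio divided by one plus the ratio of those two rates. With the load in its place, the share becomes 81.0%.

The forecast names starting complex at 81%, between 77% and 85%, noting that “the ligand binds only about as much catalyst as remains free”.

The flask gives starting complex at 80.9% after 45.3 min, and its ratio to enzyme reads 17.2 against my load of 17.2. The back reaction of idle complex holds the apparent order in enzyme at 10% conversion at 0.69, and the run with that step one-way gives 4.9. With 15.0% of the starting material left and c(second substrate) put at 9.89 mM, the level at which dissolution matches the rate of making product after 211 min, the load falls to 2.77, which gives 54.1% against the 54.7% the flask shows after 259 min.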